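**Strategy**

The 2,3-dihydrobenzofuran ring is disconnected at its aryl C3a–C3 bond and its O1–C2 bond. Carbons C3 and C2 and the attached C(CH3)2 carbon map onto isoprene, and the ortho-related C3a and O1 onto an ortho-bromophenol. An enantioselective palladium-catalyzed Heck/Tsuji–Trost [3+2] heteroannulation of 3-bromo-4-hydroxybenzaldehyde with isoprene therefore builds this ring, both bonds and the C2 stereocenter in one operation; the isopropenyl group is hydrated afterwards. The derived benzylic bromide then alkylates a 3-benzyloxy-4-arylbutenolide-5-carboxylate, made from an arylpyruvate and methyl glyoxylate, under chiral phase-transfer catalysis to set the quaternary lactone carbon, and hydrogenolysis completes the target.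

Key step: step 1

Assumption: both antipodes of the chiral phosphine ligand (step 1) and of the chiral ammonium catalyst (step 8) are accessible; the sense of induction is not predicted here, and the antipode that gives the stated configuration is to be chosen in a small-scale trial.
Assumption: methyl glyoxylate 11 is used as freshly cracked monomer.

**Route**

Step 1
Reactants: 1 3-bromo-4-hydroxybenzaldehyde; 2 isoprene (excess)
Product: 3 (S)-2-(prop-1-en-2-yl)-2,3-dihydro-1-benzofuran-5-carbaldehyde
Conditions: Pd2(dba)3 (cat.), chiral N-tert-butanesulfinyl aminomethyl monophosphine ligand (Sadphos type), PhONa, CH2Cl2, 40 °C, sealed tube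
Reagents that add atoms: none
Why: Oxidative addition of zerovalent palladium into the C–Br bond of 1 is followed by migratory insertion of the monosubstituted C3=C4 double bond of isoprene, which joins the aryl carbon to the terminal CH2 and leaves a 2-methyl-substituted η3-allylpalladium unit; the neighboring phenoxide then attacks the internal allyl terminus to form the O–CH bond and release the catalyst. The closest known reaction type is the Larock heteroannulation of 1,3-dienes with ortho-halophenols in its enantioselective Heck/Tsuji–Trost form with chiral monophosphine ligands. The one ring that closes, the dihydrofuran, does so by a 5-exo allylic etherification in which the isopropenyl double bond stays outside the ring. The C2 stereocenter is set by the catalyst: the chiral ligand decides which face of the equilibrating (π–σ–π) allyl unit the phenoxide attacks, and the ligand antipode that gives (S) is used. The step needs regioselectivity twice (insertion at C3=C4 rather than at the 1,1-disubstituted C1=C2 bond, and O-attack at the internal rather than the terminal allyl carbon), secured by the lower substitution of C3=C4 and by the preference for a five- over a seven-membered ring, while the aldehyde is a spectator.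

Step 2
Reactants: 3 (S)-2-(prop-1-en-2-yl)-2,3-dihydro-1-benzofuran-5-carbaldehyde
Product: 4 [(S)-2-(prop-1-en-2-yl)-2,3-dihydro-1-benzofuran-5-yl]methanol
Conditions: NaBH4, MeOH, 0 °C
Reagents that add atoms: none
Why: Borohydride reduction of the aryl aldehyde should leave the isopropenyl group and the C2 stereocenter untouched.

Step 3
Reactants: 4 [(S)-2-(prop-1-en-2-yl)-2,3-dihydro-1-benzofuran-5-yl]methanol
Product: 5 2-[(S)-5-(hydroxymethyl)-2,3-dihydro-1-benzofuran-2-yl]propan-2-ol
Conditions: Co(acac)2 (cat.), PhSiH3, O2 (1 atm), THF, rt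
Reagents that add atoms: dioxygen, O=O
Why: Mukaiyama hydration: hydrogen-atom transfer from a cobalt hydride to the 1,1-disubstituted alkene gives the tertiary radical, which is trapped by O2 and reduced to the Markovnikov tertiary alcohol without involving the C2–H bond.

Step 4
Reactants: 5 2-[(S)-5-(hydroxymethyl)-2,3-dihydro-1-benzofuran-2-yl]propan-2-ol
Product: 6 2-[(S)-5-(bromomethyl)-2,3-dihydro-1-benzofuran-2-yl]propan-2-ol
Conditions: CBr4, PPh3, CH2Cl2, 0 °C; used at once without storage
Reagents that add atoms: carbon tetrabromide, BrC(Br)(Br)Br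
Why: The Appel reaction should convert the unhindered primary benzylic alcohol much faster than the hindered tertiary alcohol, and the labile 4-alkoxybenzylic bromide is carried on directly.

Step 5
Reactants: 7 1-(benzyloxy)-4-(chloromethyl)benzene; 8 dimethyl oxalate (excess)
Product: 10 methyl 3-[4-(benzyloxy)phenyl]-2-oxopropanoate, via benzylic Grignard reagent 9 (not isolated)
Conditions: Mg, THF, 0 °C; then slow addition to 8, THF, −78 °C; aq. NH4Cl
Reagents that add atoms: none
Why: Acylation of a benzylic Grignard reagent by an oxalate diester stops after one addition because the tetrahedral magnesium alkoxide persists at low temperature until work-up.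

Step 6
Reactants: 10 methyl 3-[4-(benzyloxy)phenyl]-2-oxopropanoate; 11 methyl glyoxylate (excess)
Product: 13 methyl 3-[4-(benzyloxy)phenyl]-4-hydroxy-5-oxo-2,5-dihydrofuran-2-carboxylate (racemic), via aldol adduct 12 (not isolated)
Conditions: Et3N, CH2Cl2, 0 °C to rt; then 1 M HCl
Reagents that add atoms: none
Why: Crossed aldol addition of the readily enolized arylpyruvate through its benzylic carbon to the non-enolizable glyoxylate aldehyde, then five-membered lactonization onto the keto ester and enolization, gives the isotetronic acid; its C5 center is left racemic because step 8 planarizes it.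

Step 7
Reactants: 13 methyl 3-[4-(benzyloxy)phenyl]-4-hydroxy-5-oxo-2,5-dihydrofuran-2-carboxylate (racemic)
Product: 14 methyl 4-(benzyloxy)-3-[4-(benzyloxy)phenyl]-5-oxo-2,5-dihydrofuran-2-carboxylate (racemic)
Conditions: BnOH, PPh3, DIAD, THF, 0 °C to rt
Reagents that add atoms: benzyl alcohol, OCc1ccccc1
Why: Mitsunobu etherification of the acidic enol hydroxyl runs under neutral conditions, so no C5 carbanion forms and C-benzylation is avoided.

Step 8
Reactants: 14 methyl 4-(benzyloxy)-3-[4-(benzyloxy)phenyl]-5-oxo-2,5-dihydrofuran-2-carboxylate (racemic); 6 2-[(S)-5-(bromomethyl)-2,3-dihydro-1-benzofuran-2-yl]propan-2-ol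
Product: 15 methyl (R)-4-(benzyloxy)-3-[4-(benzyloxy)phenyl]-2-{[(S)-2-(2-hydroxypropan-2-yl)-2,3-dihydro-1-benzofuran-5-yl]methyl}-5-oxo-2,5-dihydrofuran-2-carboxylate
Conditions: chiral N-spiro bis(binaphthyl) quaternary ammonium bromide with 3,4,5-trifluorophenyl groups (cat.), solid Cs2CO3, toluene, −20 °C
Reagents that add atoms: none
Why: Proposed new method: deprotonation of the acidic C5–H of 14 (alpha to the ester, gamma to the lactone carbonyl) gives a planar push–pull 2-furanolate held in a tight ion pair by the chiral ammonium cation, and the benzylic bromide should attack C5 (the ester-bearing terminus, whose alkylation restores the conjugated 3-alkoxybutenolide, whereas C3 is shielded by the benzyloxy group) on the face the catalyst leaves open, so the quaternary center is set by the catalyst (antipode chosen for R) independently of the remote center of 6; the closest known reaction type is the asymmetric phase-transfer benzylation of oxygen-substituted, ester-stabilized carbon acids such as phthalide-3-carboxylates and 2-acyloxymalonates, which has not been shown on a butenolide dienolate with a competing C3 terminus.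

Step 9
Reactants: 15 methyl (R)-4-(benzyloxy)-3-[4-(benzyloxy)phenyl]-2-{[(S)-2-(2-hydroxypropan-2-yl)-2,3-dihydro-1-benzofuran-5-yl]methyl}-5-oxo-2,5-dihydrofuran-2-carboxylate
Product: 16 methyl (R)-4-hydroxy-3-(4-hydroxyphenyl)-2-{[(S)-2-(2-hydroxypropan-2-yl)-2,3-dihydro-1-benzofuran-5-yl]methyl}-5-oxo-2,5-dihydrofuran-2-carboxylate
Conditions: H2 (1 atm), Pd/C, EtOAc, rt
Reagents that add atoms: none
Why: Hydrogenolysis should cleave the aryl benzyl ether and the enol benzyl ether, while the tetrasubstituted butenolide alkene, the lactone, the ester, the tertiary alcohol and both stereocenters are not affected.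

**Compound list**

1 | 3-bromo-4-hydroxybenzaldehyde | O=Cc1ccc(O)c(Br)c1 | starting material
2 | isoprene (2-methylbuta-1,3-diene) | C=CC(C)=C | starting material
3 | (S)-2-(prop-1-en-2-yl)-2,3-dihydro-1-benzofuran-5-carbaldehyde | O=Cc1ccc2c(c1)C[C@@H](C(C)=C)O2 | intermediate
4 | [(S)-2-(prop-1-en-2-yl)-2,3-dihydro-1-benzofuran-5-yl]methanol | OCc1ccc2c(c1)C[C@@H](C(C)=C)O2 | intermediate
5 | 2-[(S)-5-(hydroxymethyl)-2,3-dihydro-1-benzofuran-2-yl]propan-2-ol | OCc1ccc2c(c1)C[C@@H](C(C)(C)O)O2 | intermediate
6 | 2-[(S)-5-(bromomethyl)-2,3-dihydro-1-benzofuran-2-yl]propan-2-ol | BrCc1ccc2c(c1)C[C@@H](C(C)(C)O)O2 | intermediate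
7 | 1-(benzyloxy)-4-(chloromethyl)benzene | ClCc1ccc(OCc2ccccc2)cc1 | starting material
8 | dimethyl oxalate | COC(=O)C(=O)OC | starting material
9 | [4-(benzyloxy)benzyl]magnesium chloride (not isolated) | Cl[Mg]Cc1ccc(OCc2ccccc2)cc1 | intermediate
10 | methyl 3-[4-(benzyloxy)phenyl]-2-oxopropanoate | COC(=O)C(=O)Cc1ccc(OCc2ccccc2)cc1 | intermediate
11 | methyl glyoxylate | COC(=O)C=O | starting material
12 | dimethyl 3-[4-(benzyloxy)phenyl]-2-hydroxy-4-oxopentanedioate (diastereomer mixture, not isolated) | COC(=O)C(O)C(c1ccc(OCc2ccccc2)cc1)C(=O)C(=O)OC | intermediate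
13 | methyl 3-[4-(benzyloxy)phenyl]-4-hydroxy-5-oxo-2,5-dihydrofuran-2-carboxylate (racemic) | COC(=O)C1OC(=O)C(O)=C1c1ccc(OCc2ccccc2)cc1 | intermediate
14 | methyl 4-(benzyloxy)-3-[4-(benzyloxy)phenyl]-5-oxo-2,5-dihydrofuran-2-carboxylate (racemic) | COC(=O)C1OC(=O)C(OCc2ccccc2)=C1c1ccc(OCc2ccccc2)cc1 | intermediate
15 | methyl (R)-4-(benzyloxy)-3-[4-(benzyloxy)phenyl]-2-{[(S)-2-(2-hydroxypropan-2-yl)-2,3-dihydro-1-benzofuran-5-yl]methyl}-5-oxo-2,5-dihydrofuran-2-carboxylate | COC(=O)[C@]1(Cc2ccc3c(c2)C[C@@H](C(C)(C)O)O3)OC(=O)C(OCc2ccccc2)=C1c1ccc(OCc2ccccc2)cc1 | intermediate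
16 | methyl (R)-4-hydroxy-3-(4-hydroxyphenyl)-2-{[(S)-2-(2-hydroxypropan-2-yl)-2,3-dihydro-1-benzofuran-5-yl]methyl}-5-oxo-2,5-dihydrofuran-2-carboxylate | COC(=O)[C@]1(Cc2ccc3c(c2)C[C@@H](C(C)(C)O)O3)OC(=O)C(O)=C1c1ccc(O)cc1 | target

**Count**

Total step count: 9
Longest linear sequence: 6 steps (steps 1, 2, 3, 4, 8, 9)

**Steps most likely to fail**

1. Step 8 (Proposed new method). The process at risk is facial discrimination within the chiral ion pair, so that both configurations of the quaternary carbon could form; attack of the ambident furanolate at C3 or at oxygen could also compete. Fallback: setting out from 14 and 6, the benzylation would be run without a chiral catalyst (Cs2CO3, DMF, 0 °C), an ordinary C-alkylation of a stabilized carbanion by a benzylic bromide. It would give 15 together with its C5 epimer, methyl (S)-4-(benzyloxy)-3-[4-(benzyloxy)phenyl]-2-{[(S)-2-(2-hydroxypropan-2-yl)-2,3-dihydro-1-benzofuran-5-yl]methyl}-5-oxo-2,5-dihydrofuran-2-carboxylate F1. Because the dihydrobenzofuran center is fixed, the two are diastereomers and would be separated by preparative HPLC; the route is rejoined at 15.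

2. Step 1 (key step). The processes at risk are loss of regiocontrol in the diene insertion (aryl transfer to C1, leading to the 2-methyl-2-vinyl isomer), β-hydride elimination to an aryl diene before C–O bond formation, and weak enantiofacial control at the allyl stage. Fallback: setting out from 1, a domino Sonogashira coupling and 5-endo cyclization with 2-methylbut-3-yn-2-ol (Pd(PPh3)2Cl2, CuI, Et3N, DMF, 80 °C) would form the same aryl C–C and O–C ring bonds in one operation. It would give 2-(2-hydroxypropan-2-yl)-1-benzofuran-5-carbaldehyde F2 with the tertiary alcohol already in place. NaBH4 reduction would give 2-[5-(hydroxymethyl)-1-benzofuran-2-yl]propan-2-ol F3. Enantioselective hydrogenation of the furan C2=C3 bond (Ru(cod)(2-methylallyl)2, chiral N-heterocyclic carbene ligand from its imidazolinium salt, KOtBu, H2, hexane) would then set the C2 center and rejoin the route at 5.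

3. Step 6. The processes at risk are self-condensation of the enolizable pyruvate 10 (homo-aldol and lactonization) outrunning the crossed addition, and base-induced oligomerization of the glyoxylate. Fallback: setting out from 10, silylation (TMSCl, Et3N, CH2Cl2) would give the silyl enol ether methyl (Z)-3-[4-(benzyloxy)phenyl]-2-[(trimethylsilyl)oxy]prop-2-enoate F4. Its Mukaiyama aldol addition to 11 (TiCl4, CH2Cl2, −78 °C) fixes the donor role without base. Acidic work-up would desilylate the adduct to 12, which lactonizes, so the route is rejoined at 13.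

**Further compounds**

F1 | step 8 | methyl (S)-4-(benzyloxy)-3-[4-(benzyloxy)phenyl]-2-{[(S)-2-(2-hydroxypropan-2-yl)-2,3-dihydro-1-benzofuran-5-yl]methyl}-5-oxo-2,5-dihydrofuran-2-carboxylate | COC(=O)[C@@]1(Cc2ccc3c(c2)C[C@@H](C(C)(C)O)O3)OC(=O)C(OCc2ccccc2)=C1c1ccc(OCc2ccccc2)cc1
F2 | step 1 | 2-(2-hydroxypropan-2-yl)-1-benzofuran-5-carbaldehyde | O=Cc1ccc2oc(C(C)(C)O)cc2c1
F3 | step 1 | 2-[5-(hydroxymethyl)-1-benzofuran-2-yl]propan-2-ol | OCc1ccc2oc(C(C)(C)O)cc2c1
F4 | step 6 | methyl (Z)-3-[4-(benzyloxy)phenyl]-2-[(trimethylsilyl)oxy]prop-2-enoate | COC(=O)/C(O[Si](C)(C)C)=C/c1ccc(OCc2ccccc2)cc1
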